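## Analysis of the target

The target 26 is a 3,3''-linked biflavanone: two 2-aryl-2,3-dihydro-4H-chromen-4-one units joined by a single bond between C3A and C3B. Unit A is a 7-hydroxyflavanone and unit B a 5,7-dihydroxyflavanone, and each carries a 4-hydroxyphenyl group at C2. The four stereocentres C2A, C3A, C3B and C2B are contiguous and are 2S,3R in both units, so in each pyranone ring the aryl group and the C3 substituent are trans (diequatorial). The C2A–C3A–C3B–C2B core is locally C2-symmetric, but the two benzo rings differ, so the molecule is not. Sensitive points are the C3 hydrogens (α to a ketone and β to the ring oxygen, so base opens the pyranone by retro-oxa-Michael reaction and scrambles C2 and C3), the five phenols, and the C4A/C4B 1,4-dicarbonyl pair, which strong acid can dehydrate to a furan. The difficulty is to make the crowded C3A–C3B bond between two unlike halves without a statistical mixture of dimers, and to fix four adjacent centres. The plan rests on one feature: C2A and C2B are 4-hydroxybenzylic carbons, each bonded to a phenolic oxygen (O1A, O1B) that sits ortho to an aryl ketone, so both C–O bonds can be made last by oxidising benzylic C–H bonds of an open-chain 2,3-bis(4-hydroxybenzyl)-1,4-diketone that already holds C3A and C3B.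

## Retrosynthetic reasoning

Target 26 is traced back to its tris-acetal 25, in which O7A, O5B and O7B are capped. These three oxygens are the only non-chelated hydroxyls of the two acylated rings. Capping them keeps those rings out of the oxidation that precedes, and mild acidic methanolysis removes the caps at the end.

In 25 the bonds O1A–C2A and O1B–C2B are cut, which opens both pyranone rings and leads to the diketone 23. The cut is placed here because both carbons are para-hydroxybenzylic. Forward, a quinone oxidant turns each 4-hydroxybenzyl CH2 of 23 into a para-quinone methide, and the neighbouring ketone-chelated phenol adds to it. Cutting C3A–C3B in a bis-flavanone instead would mean coupling two different enolates with no control over pairing or configuration. The chosen cut gives two rings and two stereocentres in one operation, and leaves an acyclic problem with only two centres, C3A and C3B, in a C2-symmetric environment.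

Diketone 23 needs free 4-hydroxybenzyl phenols and one free ortho hydroxyl per ketone, with acetals on the rest. The benzyl-arene phenols are kept as benzyl ethers from the start and released last by hydrogenolysis of 22. The ortho/para pattern of 22 comes from the pentahydroxy diketone 21, where the hydrogen bond to each carbonyl shields exactly the hydroxyls that must stay free. Compound 21 comes from the fully acetal-capped diketone 20 by acidic methanolysis. This two-step detour is accepted because the aryl nucleophiles that build 20 must be fully capped, and ortho and para oxygens are most reliably told apart once the ketone is present.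

In 20 the bond between C4A and the resorcinol ring is cut, giving the S-phenyl thioester 14 and the boronic acid 19. A palladium/copper thioester–boronic acid coupling forms this ketone under neutral conditions. An organolithium at this stage would meet the ketone and the two α-stereocentres already present. The boronic acid 19 is taken back through bromide 16 to 4-bromoresorcinol 15, whose bromine fixes the acylation site.

Thioester 14 is derived from keto acid 13, and in 13 the bond between C4B and the phloroglucinol ring is cut. This gives aryllithium 12 (from 11, from phloroglucinol 10) and the anhydride 9. Because 9 is C2-symmetric, either carbonyl gives the same keto acid, so the two different arenes are installed one after the other on a homodimer and the heterodimer problem does not arise. The hindered arene goes in first so that the ketone it creates is shielded during the later steps.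

Anhydride 9 comes from diacid 8, and 8 from the bis-imide 6 by cleavage of the auxiliary. In 6 the C3A–C3B bond is cut symmetrically, giving two molecules of imide 4. Forward, oxidative homocoupling of the enolate of 4 forms this bond, and the auxiliary 2 sets both centres at once. Imide 4 is assembled from acid 1 and auxiliary 2.

## Alternatives that were turned down

Alternative 1: The bond cut is C4aB–C5B inside the phloroglucinol ring of unit B, so this arene is built by a polyketide-type Claisen condensation. Forward, the 6-(acylmethyl)-4-hydroxy-2-pyranone A1 would be opened by magnesium dimethoxide A2 to a triketo ester. A1 already contains the finished unit A flavanone, C3B and a silyl-protected C2B carbinol. The C4aB methylene of the triketo ester then attacks the ester carbonyl and, after enolisation, gives the 2,4,6-trihydroxyphenyl ketone A3.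
- For: the chain itself dictates the oxygenation pattern of ring B. No aryl–acyl bond has to be forced onto a di-ortho-substituted arene. No oxidant meets a free phenol.
- Against: the basic medium created by A2 acts on a molecule whose unit A pyranone can open by retro-oxa-Michael reaction and whose C3A and C3B hydrogens are α to carbonyls. Aldol-type folding of the triketo ester competes with the Claisen mode. A1 must already carry all four stereocentres, and this disconnection does not say how they are made. After A3 the unit B pyranone still has to be closed by an invertive etherification at an easily ionised 4-alkoxybenzylic carbon, followed by deprotection.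
- Comparison: Alternative 1 is stronger in avoiding oxidation chemistry on a polyphenol. In exchange, its key step builds one carbocycle and no stereocentre and it is clearly longer, whereas oxidation of 23 closes two heterocycles and sets two centres under the control of two that one auxiliary has fixed.

Alternative 2: The bond cut is C3B–C4B of the unit B pyranone, with the O1B–C2B ether already in place as a tether. Forward, the aldehyde A4 (an (E)-3-alkylidene flavanone of unit A whose side chain carries C2B and the formyl-bearing aryl ether) would be reduced by samarium diiodide A5. The ketyl at C4B adds to C3B, the β-carbon of the enone, in a six-membered closure, and the samarium enolate is protonated at C3A to give the C4B alcohol A6.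
- For: ketyl–enone cyclisations to six-membered rings are dependable. The two unlike halves are joined by a tether beforehand, so no dimer statistics arise. The conditions are neutral and tolerate acetals.
- Against: C3B and C3A (and a C4B carbinol centre that is later destroyed) are all set at once, with only C2A and C2B as control elements, and C3A is fixed by a kinetic protonation. The aryloxy group at C2B is a leaving group next to the enone β-carbon, so electron transfer from A5 to the easily reduced aryl enone can expel the phenoxide instead of closing the ring. An extra oxidation of the C4B alcohol and removal of five acetals follow. Enantiopure A4 needs separate asymmetric syntheses of C2A and C2B.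
- Comparison: on convergence Alternative 2 is at least as good, since the halves are made separately. The chosen plan offers a single chiral source, stereo-relay to C2A and C2B, two rings in one step and a shorter end game.

Alternative 3: The bonds cut are C8A–C8aA and C4aA–C5A, so the benzo ring of unit A is made last by cycloaddition. Forward, the bromo dihydropyranone A7 would react across C4aA=C8aA with 1-methoxy-3-(trimethylsilyloxy)buta-1,3-diene A8 in a Diels–Alder reaction. Elimination of the methoxy group and of bromide then aromatises the adduct to the 7-hydroxy compound A9.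
- For: the diene polarity fixes the position of the 7-hydroxyl without ambiguity. That hydroxyl emerges free and differentiated from the four acetal-capped ones.
- Against: C4aA=C8aA is the enol-ether double bond of a vinylogous ester and a poor dienophile, even with the bromine. The heat or Lewis acid needed, and the base for aromatisation, act on a 2,3-disubstituted dihydropyranone that can open by β-elimination. A7 already contains all four stereocentres and the C3A–C3B bond, so the real problems are left to unspecified earlier steps.
- Comparison: on regiochemical certainty for ring A the alternative is as strong. The chosen plan gets the same certainty from the bromine of 15, and its key step forms two rings and two stereocentres instead of one benzo ring.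

Key step: step 14

Assumption: acid 1 and 4-bromoresorcinol 15 are treated as catalogue compounds (1 is otherwise one O-benzylation away from the free phenol acid), and the enolate homocoupling is taken to follow the facial rule of auxiliary-controlled enolate alkylation, which makes the (R)-auxiliary the one that gives the (S,S) core.

## Route

Step 1
Reactants: 1 3-[4-(benzyloxy)phenyl]propanoic acid; 2 (R)-4-benzyl-1,3-oxazolidin-2-one
Product: 4 (R)-4-benzyl-3-{3-[4-(benzyloxy)phenyl]propanoyl}-1,3-oxazolidin-2-one, via mixed pivalic anhydride 3 (not isolated)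
Conditions: t-BuCOCl, Et3N, THF, −20 °C; then LiCl, 2, −20 °C → rt
Reagents that add atoms: none
Why: Mixed-anhydride N-acylation of an oxazolidinone; the pivaloyl carbonyl is shielded, so nitrogen attacks the arylpropanoyl carbonyl. No stereocentre is formed.

Step 2
Reactants: 4 (R)-4-benzyl-3-{3-[4-(benzyloxy)phenyl]propanoyl}-1,3-oxazolidin-2-one (two molecules)
Product: 6 (2S,3S)-2,3-bis[4-(benzyloxy)benzyl]-1,4-bis[(R)-4-benzyl-2-oxo-1,3-oxazolidin-3-yl]butane-1,4-dione, via lithium Z-enolate 5 (not isolated)
Conditions: LiN(i-Pr)2, THF, −78 °C; then TiCl4, −78 °C → rt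
Reagents that add atoms: none
Why: Oxidative enolate homocoupling: tetravalent titanium oxidises the chelated Z-enolate by one electron and the α-carbonyl radicals (or radical plus enolate) join at carbon, forming C3A–C3B. Each partner reacts on the face away from the benzyl group of the auxiliary, as in auxiliary-controlled alkylation, so the (R)-auxiliary should give S at both new centres and favour the C2-symmetric dimer over the meso one.

Step 3
Reactants: 6 (2S,3S)-2,3-bis[4-(benzyloxy)benzyl]-1,4-bis[(R)-4-benzyl-2-oxo-1,3-oxazolidin-3-yl]butane-1,4-dione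
Product: 8 (2S,3S)-2,3-bis[4-(benzyloxy)benzyl]butanedioic acid, via bis-peroxy acid 7 (not isolated)
Conditions: LiOH, 30% H2O2, THF–H2O (3:1), 0 °C; then aq Na2SO3; HCl to pH 2
Reagents that add atoms: hydrogen peroxide, OO
Why: Hydroperoxide cleavage of N-acyloxazolidinones: the hydroperoxide anion attacks the exocyclic carbonyl even in hindered imides and is too weakly basic to epimerise the α-centres. Sulfite reduces the peracid, and the auxiliary is recovered.

Step 4
Reactants: 8 (2S,3S)-2,3-bis[4-(benzyloxy)benzyl]butanedioic acid
Product: 9 (3S,4S)-3,4-bis[4-(benzyloxy)benzyl]oxolane-2,5-dione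
Conditions: DCC, CH2Cl2, 0 °C → rt
Reagents that add atoms: none
Why: Carbodiimide dehydration of a 1,2-diacid to the five-membered cyclic anhydride under neutral conditions. The trans arrangement is the more stable one for a 3,4-disubstituted succinic anhydride, so the centres should not move.

Step 5
Reactants: 10 phloroglucinol
Product: 11 1,3,5-tris(methoxymethoxy)benzene
Conditions: MeOCH2Cl, i-Pr2NEt, DMF, 0 °C → rt
Reagents that add atoms: chloromethyl methyl ether, COCCl
Why: O-alkylation of phenols with a hard α-chloro ether, which favours oxygen over ring carbon.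

Step 6
Reactants: 11 1,3,5-tris(methoxymethoxy)benzene; 9 (3S,4S)-3,4-bis[4-(benzyloxy)benzyl]oxolane-2,5-dione
Product: 13 (2S,3S)-2,3-bis[4-(benzyloxy)benzyl]-4-oxo-4-[2,4,6-tris(methoxymethoxy)phenyl]butanoic acid, via aryllithium 12 (not isolated)
Conditions: 11, n-BuLi, THF, 0 °C; cannulated into 9, THF, −78 °C; AcOH quench at −78 °C
Reagents that add atoms: none
Why: Directed ortho-lithiation between two acetal oxygens, then addition of the aryllithium to a cyclic anhydride. The reaction stops at the keto carboxylate because the carboxylate is inert and the new ketone is flanked by two ortho substituents. The anhydride is C2-symmetric, so both carbonyls give the same product, and inverse addition with no excess base leaves the α-centres alone.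

Step 7
Reactants: 13 (2S,3S)-2,3-bis[4-(benzyloxy)benzyl]-4-oxo-4-[2,4,6-tris(methoxymethoxy)phenyl]butanoic acid
Product: 14 S-phenyl (2S,3S)-2,3-bis[4-(benzyloxy)benzyl]-4-oxo-4-[2,4,6-tris(methoxymethoxy)phenyl]butanethioate
Conditions: PhSH, EDC·HCl, DMAP (cat.), CH2Cl2, 0 °C → rt
Reagents that add atoms: thiophenol, Sc1ccccc1
Why: Steglich-type carbodiimide thioesterification; no acid is present, so the acetals survive.

Step 8
Reactants: 15 4-bromobenzene-1,3-diol
Product: 16 1-bromo-2,4-bis(methoxymethoxy)benzene
Conditions: MeOCH2Cl, i-Pr2NEt, CH2Cl2, 0 °C → rt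
Reagents that add atoms: chloromethyl methyl ether, COCCl
Why: Phenol O-alkylation as in step 5.

Step 9
Reactants: 16 1-bromo-2,4-bis(methoxymethoxy)benzene
Product: 19 [2,4-bis(methoxymethoxy)phenyl]boronic acid, via aryllithium 17 (not isolated), via lithium triisopropoxyborate 18 (not isolated)
Conditions: n-BuLi, THF, −78 °C; B(Oi-Pr)3, −78 °C → rt; aq NH4Cl
Reagents that add atoms: triisopropyl borate, CC(C)OB(OC(C)C)OC(C)C; water, O
Why: Bromine–lithium exchange is faster than ring deprotonation and puts lithium on the former C–Br carbon, ortho to one acetal oxygen and para to the other. Borate trapping and hydrolysis is the standard arylboronic acid synthesis.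

Step 10
Reactants: 14 S-phenyl (2S,3S)-2,3-bis[4-(benzyloxy)benzyl]-4-oxo-4-[2,4,6-tris(methoxymethoxy)phenyl]butanethioate; 19 [2,4-bis(methoxymethoxy)phenyl]boronic acid
Product: 20 (2S,3S)-2,3-bis[4-(benzyloxy)benzyl]-1-[2,4-bis(methoxymethoxy)phenyl]-4-[2,4,6-tris(methoxymethoxy)phenyl]butane-1,4-dione
Conditions: Pd2(dba)3 (cat.), tri(2-furyl)phosphine (cat.), Cu(O2C-C4H3S) (copper thiophene-2-carboxylate, 1.5 equiv), THF, rt → 45 °C
Reagents that add atoms: none
Why: Liebeskind–Srogl ketone synthesis: zerovalent palladium inserts into the acyl–sulfur bond, the thiophilic monovalent copper carboxylate takes up the thiolate and activates boron for transmetalation, and reductive elimination gives the aryl ketone. The medium is base-free and neutral, so the existing ketone, both α-stereocentres and all ethers should be untouched.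

Step 11
Reactants: 20 (2S,3S)-2,3-bis[4-(benzyloxy)benzyl]-1-[2,4-bis(methoxymethoxy)phenyl]-4-[2,4,6-tris(methoxymethoxy)phenyl]butane-1,4-dione
Product: 21 (2S,3S)-2,3-bis[4-(benzyloxy)benzyl]-1-(2,4-dihydroxyphenyl)-4-(2,4,6-trihydroxyphenyl)butane-1,4-dione
Conditions: HCl (3 M in MeOH), THF, 40 °C
Reagents that add atoms: none
Why: Acid-catalysed transacetalisation of the five aryl methoxymethyl ethers to the solvent. Benzyl ethers are stable, and moderate temperature with a stop at full conversion limits acid-catalysed enolisation.

Step 12
Reactants: 21 (2S,3S)-2,3-bis[4-(benzyloxy)benzyl]-1-(2,4-dihydroxyphenyl)-4-(2,4,6-trihydroxyphenyl)butane-1,4-dione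
Product: 22 (2S,3S)-2,3-bis[4-(benzyloxy)benzyl]-1-[2-hydroxy-4-(methoxymethoxy)phenyl]-4-[2-hydroxy-4,6-bis(methoxymethoxy)phenyl]butane-1,4-dione
Conditions: MeOCH2Cl (3.2 equiv), i-Pr2NEt, CH2Cl2, 0 °C
Reagents that add atoms: chloromethyl methyl ether, COCCl
Why: Chelation-differentiated O-alkylation, routine for 2,4-dihydroxy- and 2,4,6-trihydroxyphenyl ketones. The hydroxyl hydrogen-bonded to each carbonyl is much less nucleophilic, so three equivalents should cap O4 of the resorcinol ring and O4 and O6 of the phloroglucinol ring and leave one ortho hydroxyl on each ketone.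

Step 13
Reactants: 22 (2S,3S)-2,3-bis[4-(benzyloxy)benzyl]-1-[2-hydroxy-4-(methoxymethoxy)phenyl]-4-[2-hydroxy-4,6-bis(methoxymethoxy)phenyl]butane-1,4-dione
Product: 23 (2S,3S)-2,3-bis(4-hydroxybenzyl)-1-[2-hydroxy-4-(methoxymethoxy)phenyl]-4-[2-hydroxy-4,6-bis(methoxymethoxy)phenyl]butane-1,4-dione
Conditions: H2 (1 atm), Pd/C, EtOAc–THF, rt
Reagents that add atoms: none
Why: Hydrogenolysis of aryl benzyl ethers. Acetals and the electron-rich, chelated aryl ketones are inert at one atmosphere and room temperature.

Step 14
Reactants: 23 (2S,3S)-2,3-bis(4-hydroxybenzyl)-1-[2-hydroxy-4-(methoxymethoxy)phenyl]-4-[2-hydroxy-4,6-bis(methoxymethoxy)phenyl]butane-1,4-dione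
Product: 25 (2S,3R)-2-(4-hydroxyphenyl)-3-[(2S,3R)-2-(4-hydroxyphenyl)-5,7-bis(methoxymethoxy)-4-oxo-3,4-dihydro-2H-chromen-3-yl]-7-(methoxymethoxy)-2,3-dihydro-4H-chromen-4-one, via bis-quinone methide 24 (not isolated)
Conditions: DDQ (2.1 equiv), 1,4-dioxane (0.01 M), rt
Reagents that add atoms: none
Why: DDQ abstracts hydride from each 4-hydroxybenzylic CH2 through its charge-transfer complex with the phenol, and loss of the phenolic proton gives the para-quinone methide (drawn as the doubly oxidised form 24, although the two ends need not react at the same time); the ketone-chelated ortho-phenol of the neighbouring aryl ketone then adds to the exocyclic methide carbon, restoring the arene and forming O1A–C2A and O1B–C2B. The closest known reaction type is the DDQ or Ag2O oxidative cyclisation of 4-hydroxy-2'-hydroxydihydrochalcones to flavanones through quinone methides, here run twice in one molecule. Each pyranone ring closes by a 6-exo-trig oxa-conjugate addition, whereas attack by the phenol of the other ketone would be a seven-membered closure. C2A is controlled by C3A and C2B by C3B: in the chair-like transition state and in the product the 4-hydroxyphenyl group and the large C3 substituent are both equatorial, which gives the 2,3-trans rings, and because a 4-hydroxybenzylic aryl ether can re-ionise to the quinone methide, any cis isomer should drain to trans without C3 being touched. The step needs chemoselectivity for the two 4-hydroxybenzyl groups, which the substrate secures because the acetal-capped acyl rings have no benzylic hydrogen and their only free hydroxyls are tied up in hydrogen bonds to the ketones. It also needs the intramolecular capture to outrun loss of the C3 proton from the quinone methide, which would give a ring-opened α-substituted enone and erase C3; the proximity of the phenol and the aprotic, base-free medium favour capture. Over-oxidation of the product at C2–H is held back by using two equivalents of oxidant at room temperature and high dilution.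

Step 15
Reactants: 25 (2S,3R)-2-(4-hydroxyphenyl)-3-[(2S,3R)-2-(4-hydroxyphenyl)-5,7-bis(methoxymethoxy)-4-oxo-3,4-dihydro-2H-chromen-3-yl]-7-(methoxymethoxy)-2,3-dihydro-4H-chromen-4-one
Product: 26 (2S,3R)-7-hydroxy-2-(4-hydroxyphenyl)-3-[(2S,3R)-5,7-dihydroxy-2-(4-hydroxyphenyl)-4-oxo-3,4-dihydro-2H-chromen-3-yl]-2,3-dihydro-4H-chromen-4-one
Conditions: HCl (3 M in MeOH), 40 °C
Reagents that add atoms: none
Why: Acid-catalysed transacetalisation of the three aryl methoxymethyl ethers. The 2,3-trans rings are the thermodynamic isomers, and the mild temperature should keep C3 enolisation slow.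

## Compound list

1 | 3-[4-(benzyloxy)phenyl]propanoic acid | O=C(O)CCc1ccc(OCc2ccccc2)cc1 | starting material
2 | (R)-4-benzyl-1,3-oxazolidin-2-one | O=C1N[C@H](Cc2ccccc2)CO1 | starting material
3 | 3-[4-(benzyloxy)phenyl]propanoic 2,2-dimethylpropanoic anhydride | CC(C)(C)C(=O)OC(=O)CCc1ccc(OCc2ccccc2)cc1 | intermediate
4 | (R)-4-benzyl-3-{3-[4-(benzyloxy)phenyl]propanoyl}-1,3-oxazolidin-2-one | O=C(CCc1ccc(OCc2ccccc2)cc1)N1C(=O)OC[C@H]1Cc1ccccc1 | intermediate
5 | lithium (Z)-enolate of 4 | [Li]O/C(=C\Cc1ccc(OCc2ccccc2)cc1)N1C(=O)OC[C@H]1Cc1ccccc1 | intermediate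
6 | (2S,3S)-2,3-bis[4-(benzyloxy)benzyl]-1,4-bis[(R)-4-benzyl-2-oxo-1,3-oxazolidin-3-yl]butane-1,4-dione | O=C(N1C(=O)OC[C@H]1Cc1ccccc1)[C@@H](Cc1ccc(OCc2ccccc2)cc1)[C@H](Cc1ccc(OCc2ccccc2)cc1)C(=O)N1C(=O)OC[C@H]1Cc1ccccc1 | intermediate
7 | (2S,3S)-2,3-bis[4-(benzyloxy)benzyl]butanediperoxoic acid | OOC(=O)[C@@H](Cc1ccc(OCc2ccccc2)cc1)[C@H](Cc1ccc(OCc2ccccc2)cc1)C(=O)OO | intermediate
8 | (2S,3S)-2,3-bis[4-(benzyloxy)benzyl]butanedioic acid | OC(=O)[C@@H](Cc1ccc(OCc2ccccc2)cc1)[C@H](Cc1ccc(OCc2ccccc2)cc1)C(=O)O | intermediate
9 | (3S,4S)-3,4-bis[4-(benzyloxy)benzyl]oxolane-2,5-dione | O=C1OC(=O)[C@@H](Cc2ccc(OCc3ccccc3)cc2)[C@@H]1Cc1ccc(OCc2ccccc2)cc1 | intermediate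
10 | phloroglucinol (benzene-1,3,5-triol) | Oc1cc(O)cc(O)c1 | starting material
11 | 1,3,5-tris(methoxymethoxy)benzene | COCOc1cc(OCOC)cc(OCOC)c1 | intermediate
12 | [2,4,6-tris(methoxymethoxy)phenyl]lithium | [Li]c1c(OCOC)cc(OCOC)cc1OCOC | intermediate
13 | (2S,3S)-2,3-bis[4-(benzyloxy)benzyl]-4-oxo-4-[2,4,6-tris(methoxymethoxy)phenyl]butanoic acid | OC(=O)[C@@H](Cc1ccc(OCc2ccccc2)cc1)[C@H](Cc1ccc(OCc2ccccc2)cc1)C(=O)c1c(OCOC)cc(OCOC)cc1OCOC | intermediate
14 | S-phenyl (2S,3S)-2,3-bis[4-(benzyloxy)benzyl]-4-oxo-4-[2,4,6-tris(methoxymethoxy)phenyl]butanethioate | O=C(Sc1ccccc1)[C@@H](Cc1ccc(OCc2ccccc2)cc1)[C@H](Cc1ccc(OCc2ccccc2)cc1)C(=O)c1c(OCOC)cc(OCOC)cc1OCOC | intermediate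
15 | 4-bromobenzene-1,3-diol (4-bromoresorcinol) | Oc1ccc(Br)c(O)c1 | starting material
16 | 1-bromo-2,4-bis(methoxymethoxy)benzene | COCOc1ccc(Br)c(OCOC)c1 | intermediate
17 | [2,4-bis(methoxymethoxy)phenyl]lithium | [Li]c1ccc(OCOC)cc1OCOC | intermediate
18 | lithium [2,4-bis(methoxymethoxy)phenyl]tri(propan-2-yloxy)borate | [Li+].CC(C)O[B-](OC(C)C)(OC(C)C)c1ccc(OCOC)cc1OCOC | intermediate
19 | [2,4-bis(methoxymethoxy)phenyl]boronic acid | OB(O)c1ccc(OCOC)cc1OCOC | intermediate
20 | (2S,3S)-2,3-bis[4-(benzyloxy)benzyl]-1-[2,4-bis(methoxymethoxy)phenyl]-4-[2,4,6-tris(methoxymethoxy)phenyl]butane-1,4-dione | O=C(c1ccc(OCOC)cc1OCOC)[C@@H](Cc1ccc(OCc2ccccc2)cc1)[C@H](Cc1ccc(OCc2ccccc2)cc1)C(=O)c1c(OCOC)cc(OCOC)cc1OCOC | intermediate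
21 | (2S,3S)-2,3-bis[4-(benzyloxy)benzyl]-1-(2,4-dihydroxyphenyl)-4-(2,4,6-trihydroxyphenyl)butane-1,4-dione | O=C(c1ccc(O)cc1O)[C@@H](Cc1ccc(OCc2ccccc2)cc1)[C@H](Cc1ccc(OCc2ccccc2)cc1)C(=O)c1c(O)cc(O)cc1O | intermediate
22 | (2S,3S)-2,3-bis[4-(benzyloxy)benzyl]-1-[2-hydroxy-4-(methoxymethoxy)phenyl]-4-[2-hydroxy-4,6-bis(methoxymethoxy)phenyl]butane-1,4-dione | O=C(c1ccc(OCOC)cc1O)[C@@H](Cc1ccc(OCc2ccccc2)cc1)[C@H](Cc1ccc(OCc2ccccc2)cc1)C(=O)c1c(O)cc(OCOC)cc1OCOC | intermediate
23 | (2S,3S)-2,3-bis(4-hydroxybenzyl)-1-[2-hydroxy-4-(methoxymethoxy)phenyl]-4-[2-hydroxy-4,6-bis(methoxymethoxy)phenyl]butane-1,4-dione | O=C(c1ccc(OCOC)cc1O)[C@@H](Cc1ccc(O)cc1)[C@H](Cc1ccc(O)cc1)C(=O)c1c(O)cc(OCOC)cc1OCOC | intermediate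
24 | (2S,3S)-1-[2-hydroxy-4-(methoxymethoxy)phenyl]-4-[2-hydroxy-4,6-bis(methoxymethoxy)phenyl]-2,3-bis[(4-oxocyclohexa-2,5-dien-1-ylidene)methyl]butane-1,4-dione | O=C(c1ccc(OCOC)cc1O)[C@@H](C=C1C=CC(=O)C=C1)[C@H](C=C1C=CC(=O)C=C1)C(=O)c1c(O)cc(OCOC)cc1OCOC | intermediate
25 | (2S,3R)-2-(4-hydroxyphenyl)-3-[(2S,3R)-2-(4-hydroxyphenyl)-5,7-bis(methoxymethoxy)-4-oxo-3,4-dihydro-2H-chromen-3-yl]-7-(methoxymethoxy)-2,3-dihydro-4H-chromen-4-one | O=C1c2ccc(OCOC)cc2O[C@H](c2ccc(O)cc2)[C@H]1[C@H]1C(=O)c2c(OCOC)cc(OCOC)cc2O[C@@H]1c1ccc(O)cc1 | intermediate
26 | (2S,3R)-7-hydroxy-2-(4-hydroxyphenyl)-3-[(2S,3R)-5,7-dihydroxy-2-(4-hydroxyphenyl)-4-oxo-3,4-dihydro-2H-chromen-3-yl]-2,3-dihydro-4H-chromen-4-one | O=C1c2ccc(O)cc2O[C@H](c2ccc(O)cc2)[C@H]1[C@H]1C(=O)c2c(O)cc(O)cc2O[C@@H]1c1ccc(O)cc1 | target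

## Step count and least certain steps

Total step count: 15. Longest linear sequence: 12 steps (steps 1, 2, 3, 4, 6, 7, 10, 11, 12, 13, 14, 15, from acid 1).

Step 14 (key step). Three processes could spoil it. Tautomerisation of a quinone methide by loss of the C3 proton would give a ring-opened α-substituted enone and erase a C3 centre. Further hydride abstraction at C2–H of the product, which is still 4-hydroxybenzylic, would lead on to the flavone level. Intermolecular capture of a quinone methide would give oligomers. The fallback separates oxidation from ring closure. It sets out from 23, which is oxidised with DDQ in methanol–CH2Cl2 at 0 °C, so that the solvent captures each quinone methide at once and gives the bis(benzylic methyl ether) F1 (core configuration as in 23, mixture of epimers at the two methoxy-bearing carbons). Catalytic camphorsulfonic acid in CH2Cl2 then ionises the two 4-hydroxybenzylic ethers, and the ortho-phenols close both rings by SN1 etherification under thermodynamic control. The fallback returns to the route at 25.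

Step 11. Exposure of the open-chain 1,4-diketone to acid could cause Paal–Knorr cyclodehydration to a furan or acid-catalysed epimerisation α to the ketones before all five acetals are gone. The fallback avoids global deprotection. It sets out from 20 and uses MgBr2·OEt2 in ether–CH2Cl2, which chelates between each carbonyl and one flanking acetal oxygen and should cleave only those two ortho ethers. It returns to the route at 22 and bypasses 21. It makes no new compound, hence the entry F0.

Step 6. The hindered, basic aryllithium could deprotonate the anhydride α to a carbonyl instead of adding, which would epimerise the core, or it could add twice. The fallback changes the electrophile. It sets out from 9, which is opened with N,O-dimethylhydroxylamine to the mono-(N-methoxy-N-methyl)amide acid F2. After deprotonation of the acid with LiN(SiMe3)2, aryllithium 12 adds to the amide through a stable chelated tetrahedral intermediate. Acetic acid quench returns the route to 13.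

Step 10. Oxidative addition and transmetalation could be slow at the doubly branched thioester, and the electron-rich boronic acid could protodeboronate first. The fallback replaces the cross-coupling with an organolithium acylation. It sets out from 13, which is coupled with N,O-dimethylhydroxylamine (EDC·HCl, HOBt) to the N-methoxy-N-methylamide F3. Aryllithium 17 (from 16 and n-BuLi) is then added at −78 °C, with the existing ketone shielded by its two ortho substituents. The fallback returns to the route at 20.

Step 15. Acid could induce enolisation at C3A or C3B with loss of configuration, or dehydration of the C4A/C4B dicarbonyl pair, before the three acetals are cleaved. The fallback removes the need for any late deprotection. It sets out from 21, which is hydrogenolysed (H2, Pd/C) to the heptahydroxy diketone F4. The DDQ double cyclisation is then run on F4 without protecting groups, relying on the deactivation of the two acylated rings. The fallback returns to the route at 26.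

## Further compounds

F1 | step 14 | 1-[2-hydroxy-4-(methoxymethoxy)phenyl]-4-[2-hydroxy-4,6-bis(methoxymethoxy)phenyl]-2,3-bis[(4-hydroxyphenyl)(methoxy)methyl]butane-1,4-dione (core configured as in 23; both epimers at each methoxy-bearing carbon) | O=C(c1ccc(OCOC)cc1O)[C@@H](C(OC)c1ccc(O)cc1)[C@H](C(OC)c1ccc(O)cc1)C(=O)c1c(O)cc(OCOC)cc1OCOC
F0 | step 11 | none | none
F2 | step 6 | (2S,3S)-2,3-bis[4-(benzyloxy)benzyl]-4-[methoxy(methyl)amino]-4-oxobutanoic acid | OC(=O)[C@@H](Cc1ccc(OCc2ccccc2)cc1)[C@H](Cc1ccc(OCc2ccccc2)cc1)C(=O)N(C)OC
F3 | step 10 | (2S,3S)-2,3-bis[4-(benzyloxy)benzyl]-N-methoxy-N-methyl-4-oxo-4-[2,4,6-tris(methoxymethoxy)phenyl]butanamide | CON(C)C(=O)[C@@H](Cc1ccc(OCc2ccccc2)cc1)[C@H](Cc1ccc(OCc2ccccc2)cc1)C(=O)c1c(OCOC)cc(OCOC)cc1OCOC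
F4 | step 15 | (2S,3S)-1-(2,4-dihydroxyphenyl)-2,3-bis(4-hydroxybenzyl)-4-(2,4,6-trihydroxyphenyl)butane-1,4-dione | O=C(c1ccc(O)cc1O)[C@@H](Cc1ccc(O)cc1)[C@H](Cc1ccc(O)cc1)C(=O)c1c(O)cc(O)cc1O
A1 | alternative 1 | 4-hydroxy-2-pyranone precursor: unit A 7,4'-bis(methoxymethyl) flavanone carrying at C3A the chain with C3B, the silyl-protected C2B carbinol and a 6-(2-oxoethyl)-4-hydroxy-2H-pyran-2-one | O=C1c2ccc(OCOC)cc2O[C@H](c2ccc(OCOC)cc2)[C@H]1[C@@H](C(=O)CC1=CC(O)=CC(=O)O1)[C@@H](O[Si](C)(C)C(C)(C)C)c1ccc(OCOC)cc1
A2 | alternative 1 | magnesium dimethoxide, Mg(OMe)2 | C[O-].C[O-].[Mg+2]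
A3 | alternative 1 | 2,4,6-trihydroxyphenyl ketone with open unit B pyranone (C2B tert-butyldimethylsilyl ether) | O=C1c2ccc(OCOC)cc2O[C@H](c2ccc(OCOC)cc2)[C@H]1[C@@H](C(=O)c1c(O)cc(O)cc1O)[C@@H](O[Si](C)(C)C(C)(C)C)c1ccc(OCOC)cc1
A4 | alternative 2 | (E)-3-alkylidene flavanone of unit A whose side chain carries C2B, the 4-(methoxymethoxy)phenyl group and the 2-formyl-3,5-bis(methoxymethoxy)phenyl ether | O=C1c2ccc(OCOC)cc2O[C@H](c2ccc(OCOC)cc2)/C1=C\[C@H](Oc1cc(OCOC)cc(OCOC)c1C=O)c1ccc(OCOC)cc1
A5 | alternative 2 | samarium diiodide, SmI2 | [Sm+2].[I-].[I-]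
A6 | alternative 2 | C4B alcohol of the penta-O-methoxymethyl target | O=C1c2ccc(OCOC)cc2O[C@H](c2ccc(OCOC)cc2)[C@H]1[C@H]1[C@H](O)c2c(OCOC)cc(OCOC)cc2O[C@@H]1c1ccc(OCOC)cc1
A7 | alternative 3 | 5-bromo-2,3-dihydro-4H-pyran-4-one carrying the 4-(methoxymethoxy)phenyl group at C2A and the complete tris(methoxymethyl) unit B flavanone at C3A | O=C1C(Br)=CO[C@H](c2ccc(OCOC)cc2)[C@H]1[C@H]1C(=O)c2c(OCOC)cc(OCOC)cc2O[C@@H]1c1ccc(OCOC)cc1
A8 | alternative 3 | (E)-1-methoxy-3-(trimethylsilyloxy)buta-1,3-diene | CO/C=C/C(=C)O[Si](C)(C)C
A9 | alternative 3 | target with free O7A hydroxyl and four methoxymethyl ethers | O=C1c2ccc(O)cc2O[C@H](c2ccc(OCOC)cc2)[C@H]1[C@H]1C(=O)c2c(OCOC)cc(OCOC)cc2O[C@@H]1c1ccc(OCOC)cc1
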